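**Plan**

1. Numbering (longipinane, used for the target and all tricycles): C1 ketone, C2=C3(Me), C4 and C11 cyclobutane methines (C4 next to C3, C11 next to C1), C5 cyclobutane CH, C6 quaternary (Me, CH2OAng), C7 CH–OAng, C8, C9, C10 quaternary cyclobutane carbon (Me).
2. Retrosynthesis: remove the two angelates and the enone (from a C1 carbinol and an exocyclic C3 methylene); cut C5–C6 (ester-enolate aldol onto a C5 cyclobutanone, the extra C5–O removed by radical deoxygenation); cut C4–C10 together with C5–C11 (vinylketene–alkene [2+2]); cut C1–C2 (vinylogous aldol) and C6–C7 (Reformatsky) back to geranyl acetate.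
3. Forward: acyclic chain → [2+2] closes the cyclobutanone and the six-membered ring at once → aldol closes the seven-membered ring → deoxygenation, reduction, angeloylation, oxidation/isomerization.
4. Enabling feature: C4 is bonded to C5, a carbon that can be a ketene carbonyl, and C10 is the fully substituted end of an (E)-trisubstituted C11=C10 alkene held three atoms (C3, C2, C1) from C4 — the pattern that gives bicyclo[3.1.1]heptanones by bridged ketene–alkene [2+2].
5. Stereochemistry: C7 from Noyori hydrogenation; the C1 carbinol from a catalytic asymmetric vinylogous aldol, relayed to C4/C10/C11 by allylic strain in the [2+2] and later erased to the ketone; C10 from the (E)-alkene of geranyl acetate; C6 from C7 in the aldol; C5 fixed by the ring.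

Key step: step 12

Remark: compounds 4–17 are carried as mixtures at the ester α-carbon (the future C6), which becomes a planar enolate in step 13, so their SMILES leave it undefined; the ketene acetal geometry of 11 is likewise irrelevant. Starting materials 1, 3, 10 and 23 are taken as commercial.

**Route**

Step 1
Reactants: 1 geranyl acetate
Product: 2 (2E)-3-methyl-6-oxohex-2-en-1-yl acetate
Conditions: O3 (1.0 equiv, Sudan Red end point), CH2Cl2/pyridine, −78 °C; then Me2S, −78 °C → rt
Reagents that add atoms: ozone, [O-][O+]=O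
Why: Chemoselective ozonolysis, since the isolated electron-rich isopropylidene alkene reacts much faster than the allylic-acetate alkene, and reductive work-up gives the aldehyde while the (E)-trisubstituted alkene (future C11=C10) stays intact.

Step 2
Reactants: 2 (2E)-3-methyl-6-oxohex-2-en-1-yl acetate; 3 tert-butyl 2-bromopropanoate
Product: 4 tert-butyl (6E)-8-acetoxy-3-hydroxy-2,6-dimethyloct-6-enoate (stereoisomer mixture)
Conditions: Zn dust (TMSCl-activated), THF, reflux; aq. work-up
Reagents that add atoms: none
Why: Reformatsky reaction, in which the zinc ester enolate adds only to the aldehyde and tolerates the acetate; the two new stereocenters need no control because step 3 removes one and step 13 re-sets the other.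

Step 3
Reactants: 4 hydroxy ester
Product: 5 tert-butyl (6E)-8-acetoxy-2,6-dimethyl-3-oxooct-6-enoate
Conditions: Dess–Martin periodinane, NaHCO3, CH2Cl2, 0 °C → rt
Reagents that add atoms: none
Why: Dess–Martin oxidation of the secondary alcohol to the 3-oxo ester under buffered neutral conditions that avoid acetate loss and retro-aldol cleavage.

Step 4
Reactants: 5 keto ester
Product: 6 tert-butyl (3R,6E)-8-acetoxy-3-hydroxy-2,6-dimethyloct-6-enoate (C2 epimers)
Conditions: RuCl2[(R)-BINAP] (1 mol %), H2 (50 atm), EtOH, 50 °C
Reagents that add atoms: none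
Why: Noyori asymmetric hydrogenation of a 3-oxo ester, where the keto-ester chelate on the (R)-BINAP ruthenium hydride should deliver hydrogen to one carbonyl face and give the (3R)-carbinol (C7 of the target) as with simple 3-oxo esters, the unfunctionalized trisubstituted alkene being inert.

Step 5
Reactants: 6 hydroxy ester
Product: 7 tert-butyl (3R,6E)-8-acetoxy-2,6-dimethyl-3-(triethylsilyloxy)oct-6-enoate
Conditions: TESCl, imidazole, CH2Cl2, 0 °C
Reagents that add atoms: chlorotriethylsilane, CC[Si](Cl)(CC)CC
Why: Standard silylation of a secondary alcohol; the triethylsilyl ether is chosen so that it can later be cleaved in the presence of the tert-butyldimethylsilyl ether.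

Step 6
Reactants: 7 acetate
Product: 8 tert-butyl (3R,6E)-8-hydroxy-2,6-dimethyl-3-(triethylsilyloxy)oct-6-enoate
Conditions: K2CO3 (cat.), MeOH, 0 °C
Reagents that add atoms: none
Why: Base-catalysed transesterification removes the primary acetate and should leave the hindered tert-butyl ester and the silyl ether untouched.

Step 7
Reactants: 8 allylic alcohol
Product: 9 tert-butyl (3R,6E)-2,6-dimethyl-8-oxo-3-(triethylsilyloxy)oct-6-enoate
Conditions: MnO2, CH2Cl2, rt
Reagents that add atoms: none
Why: MnO2 oxidation is selective for the allylic alcohol and keeps the (E)-geometry, giving the enal for the vinylogous aldol.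

Step 8
Reactants: 10 methyl 3-methylbut-2-enoate
Product: 11 tert-butyl[(1-methoxy-3-methylbuta-1,3-dien-1-yl)oxy]dimethylsilane
Conditions: LDA, THF, −78 °C; then TBSCl, DMPU, −78 °C → rt
Reagents that add atoms: tert-butylchlorodimethylsilane, CC(C)(C)[Si](C)(C)Cl
Why: γ-Deprotonation of the senecioate gives the extended enolate, which is O-silylated to the silyl dienol ether used as the vinylogous nucleophile.

Step 9
Reactants: 9 enal; 11 silyl dienol ether
Product: 12 12-tert-butyl 1-methyl (2E,5S,6E,10R)-5-hydroxy-3,7,11-trimethyl-10-(triethylsilyloxy)dodeca-2,6-dienedioate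
Conditions: SiCl4 (1.1 equiv), (S,S)-configured dimeric binaphthyldiamine phosphoramide (two N,N'-dimethyl-1,1'-binaphthyl-2,2'-diamine phosphoramide units joined through N,N'-dimethylpentane-1,5-diamine, 5 mol %), i-Pr2NEt (10 mol %), CH2Cl2, −78 °C; aq. NaHCO3
Reagents that add atoms: none
Why: Catalytic enantioselective vinylogous Mukaiyama aldol (Lewis-base-activated SiCl4), in which the dienol ether attacks through its γ-carbon on the Si face of the activated enal (the catalyst antipode is chosen for this face, expected to be (S,S)) to give the (5S)-carbinol (C1 of the target) and the (E)-enoate, with catalyst control over the remote C10 center.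

Step 10
Reactants: 12 allylic alcohol
Product: 13 the 5-(tert-butyldimethylsilyl) ether of 12
Conditions: TBSCl, imidazole, DMF, rt
Reagents that add atoms: tert-butylchlorodimethylsilane, CC(C)(C)[Si](C)(C)Cl
Why: Routine silylation; the robust TBS ether protects the future ketone oxygen and supplies the bulk that enforces the allylic-strain conformation used in step 12.

Step 11
Reactants: 13 diester
Product: 14 (2E,5S,6E,10R)-12-tert-butoxy-5-(tert-butyldimethylsilyloxy)-3,7,11-trimethyl-12-oxo-10-(triethylsilyloxy)dodeca-2,6-dienoic acid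
Conditions: LiOH, THF/MeOH/H2O, 40 °C; then 0.5 M HCl to pH 4, 0 °C
Reagents that add atoms: lithium hydroxide, [Li+].[OH-]
Why: Saponification differentiates the two esters, since hydroxide cleaves the methyl enoate while the tert-butyl ester resists acyl substitution under these conditions.

Step 12
Reactants: 14 dienoic acid
Product: 17 bicyclo[3.1.1]heptanone (cyclobutanone), via acid chloride 15 (not isolated), via vinylketene 16 (not isolated)
Conditions: 1-chloro-N,N,2-trimethylprop-1-en-1-amine (Ghosez reagent), CH2Cl2, 0 °C → rt; concentrate; syringe-pump addition to Et3N (5 equiv), toluene, reflux (final 0.005 M)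
Reagents that add atoms: none
Why: The Ghosez reagent gives acid chloride 15 under neutral conditions, Et3N removes HCl through the γ-methyl to give vinylketene 16, and this undergoes a thermal asynchronous [2+2] cycloaddition in which the ketene carbonyl carbon (C5) bonds to the less substituted alkene carbon C11 and C4 bonds to the fully substituted C10 that carries the developing positive charge. The closest known reaction type is the Snider intramolecular vinylketene–alkene cycloaddition of geranoyl and farnesoyl chlorides to 2-methylidenebicyclo[3.1.1]heptan-6-ones. The two new bonds close the cyclobutanone (C4–C5–C11–C10) and with it the six-membered ring C1–C2–C3–C4–C5–C11 in the bridged (crossed) mode, the fused bicyclo[3.2.0] mode being disfavoured because it would place positive charge on the monosubstituted C11. C10 is set by suprafacial addition to the (E)-alkene, which puts its methyl on the side of the C1–C3 bridge and the side chain on the side of the C5 carbonyl, and C4 and C11 follow from the bridging. The absolute sense comes from C1: with C1–H eclipsing C11=C10 to avoid allylic 1,3-strain with the C10 methyl, the tether and the OTBS group lie on opposite alkene faces, so the ketene can reach only one face. The step needs regio- and facial selectivity, secured by the polarity of the trisubstituted alkene and by the C1 stereocenter, and high dilution to suppress ketene dimerization.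

Step 13
Reactants: 17 cyclobutanone
Product: 19 tricyclic methyl oxalate, via lithium aldolate 18 (not isolated)
Conditions: LDA (1.1 equiv), THF, −78 °C (17 added slowly, 0.01 M); then ClC(O)CO2Me, −78 → −20 °C
Reagents that add atoms: methyl chlorooxoacetate, COC(=O)C(=O)Cl
Why: Intramolecular aldol addition of the lithium ester enolate to the non-enolizable, strain-activated cyclobutanone closes the seven-membered ring from the face on which the chain is held (O5 ends on the side of the C1–C3 bridge), and C6 is set by C7 because with C7–H in the enolate plane (allylic strain) the ring-forming tether and the OTES group lie on opposite faces, which places the methyl cis and the ester trans to O7; the aldolate is acylated in situ to prevent retro-aldol.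

Step 14
Reactants: 19 tricyclic methyl oxalate
Product: 20 C5-deoxy tricyclic tert-butyl ester
Conditions: Bu3SnH, AIBN (cat.), toluene, 110 °C
Reagents that add atoms: none
Why: Radical deoxygenation of a tertiary methyl oxalate (Barton–McCombie type), where stannyl radical addition and C–O scission give the C5 cyclobutyl radical, which has no elimination pathway and takes hydrogen on its only open face, C5 being locked by the ring.

Step 15
Reactants: 20 tricyclic tert-butyl ester
Product: 22 tricyclic 7,6-CH2 diol, via primary alcohol 21 (not isolated)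
Conditions: LiAlH4, THF, 0 °C → rt; Fieser work-up; then PPTS, MeOH, rt
Reagents that add atoms: none
Why: LiAlH4 reduces the hindered tert-butyl ester to the primary alcohol without touching the alkene, and mild acidic methanolysis then removes the more labile triethylsilyl ether selectively, leaving the TBS ether.

Step 16
Reactants: 22 diol; 23 angelic acid
Product: 25 bis-angelate TBS ether, via mixed anhydride 24 (not isolated)
Conditions: 23 (5 equiv), 2,4,6-trichlorobenzoyl chloride, Et3N, toluene, rt; then 22, DMAP, toluene, 80 °C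
Reagents that add atoms: none
Why: Yamaguchi esterification, in which the mixed trichlorobenzoic anhydride of angelic acid acylates both hydroxyls under DMAP catalysis, a protocol that should preserve the (Z)-geometry of the angelates.

Step 17
Reactants: 25 bis-angelate TBS ether
Product: 26 C1 alcohol
Conditions: HF·pyridine, THF/pyridine, 0 °C → rt
Reagents that add atoms: none
Why: Fluoride-mediated cleavage of the remaining silyl ether under buffered conditions that should neither hydrolyse nor isomerize the angelates.

Step 18
Reactants: 26 C1 alcohol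
Product: 28 target CNP0240716.2, via deconjugated ketone 27 (not isolated)
Conditions: Dess–Martin periodinane, NaHCO3, CH2Cl2, 0 °C → rt; then DBU (cat.), 0 °C
Reagents that add atoms: none
Why: Dess–Martin oxidation gives the β,γ-unsaturated ketone, and base-mediated enolization at C2 with γ-protonation moves the exocyclic alkene into conjugation under thermodynamic control, creating the C2=C3 enone and erasing the C1 relay stereocenter.

**Compound list**

1 | geranyl acetate, (2E)-3,7-dimethylocta-2,6-dien-1-yl acetate | CC(=O)OC/C=C(\C)CCC=C(C)C | starting material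
2 | (2E)-3-methyl-6-oxohex-2-en-1-yl acetate | CC(=O)OC/C=C(\C)CCC=O | intermediate
3 | tert-butyl 2-bromopropanoate (racemic) | CC(Br)C(=O)OC(C)(C)C | starting material
4 | tert-butyl (6E)-8-acetoxy-3-hydroxy-2,6-dimethyloct-6-enoate (stereoisomer mixture) | CC(=O)OC/C=C(\C)CCC(O)C(C)C(=O)OC(C)(C)C | intermediate
5 | tert-butyl (6E)-8-acetoxy-2,6-dimethyl-3-oxooct-6-enoate | CC(=O)OC/C=C(\C)CCC(=O)C(C)C(=O)OC(C)(C)C | intermediate
6 | tert-butyl (3R,6E)-8-acetoxy-3-hydroxy-2,6-dimethyloct-6-enoate (C2 epimers) | CC(=O)OC/C=C(\C)CC[C@@H](O)C(C)C(=O)OC(C)(C)C | intermediate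
7 | tert-butyl (3R,6E)-8-acetoxy-2,6-dimethyl-3-(triethylsilyloxy)oct-6-enoate | CC(=O)OC/C=C(\C)CC[C@@H](O[Si](CC)(CC)CC)C(C)C(=O)OC(C)(C)C | intermediate
8 | tert-butyl (3R,6E)-8-hydroxy-2,6-dimethyl-3-(triethylsilyloxy)oct-6-enoate | OC/C=C(\C)CC[C@@H](O[Si](CC)(CC)CC)C(C)C(=O)OC(C)(C)C | intermediate
9 | tert-butyl (3R,6E)-2,6-dimethyl-8-oxo-3-(triethylsilyloxy)oct-6-enoate | O=C/C=C(\C)CC[C@@H](O[Si](CC)(CC)CC)C(C)C(=O)OC(C)(C)C | intermediate
10 | methyl 3-methylbut-2-enoate | COC(=O)C=C(C)C | starting material
11 | tert-butyl[(1-methoxy-3-methylbuta-1,3-dien-1-yl)oxy]dimethylsilane | COC(O[Si](C)(C)C(C)(C)C)=CC(C)=C | intermediate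
12 | 12-tert-butyl 1-methyl (2E,5S,6E,10R)-5-hydroxy-3,7,11-trimethyl-10-(triethylsilyloxy)dodeca-2,6-dienedioate | COC(=O)/C=C(\C)C[C@H](O)/C=C(\C)CC[C@@H](O[Si](CC)(CC)CC)C(C)C(=O)OC(C)(C)C | intermediate
13 | 12-tert-butyl 1-methyl (2E,5S,6E,10R)-5-(tert-butyldimethylsilyloxy)-3,7,11-trimethyl-10-(triethylsilyloxy)dodeca-2,6-dienedioate | COC(=O)/C=C(\C)C[C@H](O[Si](C)(C)C(C)(C)C)/C=C(\C)CC[C@@H](O[Si](CC)(CC)CC)C(C)C(=O)OC(C)(C)C | intermediate
14 | (2E,5S,6E,10R)-12-tert-butoxy-5-(tert-butyldimethylsilyloxy)-3,7,11-trimethyl-12-oxo-10-(triethylsilyloxy)dodeca-2,6-dienoic acid | OC(=O)/C=C(\C)C[C@H](O[Si](C)(C)C(C)(C)C)/C=C(\C)CC[C@@H](O[Si](CC)(CC)CC)C(C)C(=O)OC(C)(C)C | intermediate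
15 | acid chloride of 14 | ClC(=O)/C=C(\C)C[C@H](O[Si](C)(C)C(C)(C)C)/C=C(\C)CC[C@@H](O[Si](CC)(CC)CC)C(C)C(=O)OC(C)(C)C | intermediate
16 | vinylketene from 15 (3-methylidene ketene; 5S, 6E, 10R as in 14) | O=C=CC(=C)C[C@H](O[Si](C)(C)C(C)(C)C)/C=C(\C)CC[C@@H](O[Si](CC)(CC)CC)C(C)C(=O)OC(C)(C)C | intermediate
17 | tert-butyl (3R)-5-[(2S)-2-(tert-butyldimethylsilyloxy)-6-methyl-4-methylidene-7-oxobicyclo[3.1.1]heptan-6-yl]-2-methyl-3-(triethylsilyloxy)pentanoate (6-methyl on the side of the C2–C4 bridge, OTBS on the side of the C7 carbonyl) | O=C1[C@H]2[C@@H](O[Si](C)(C)C(C)(C)C)CC(=C)[C@@H]1[C@@]2(C)CC[C@@H](O[Si](CC)(CC)CC)C(C)C(=O)OC(C)(C)C | intermediate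
18 | lithium C5-alkoxide of the tricyclic aldol adduct (longipinane skeleton: 1S-OTBS, 3-methylidene, 6-methyl, 6-CO2tBu trans to O7, 7R-OTES) | CC(C)(C)OC(=O)[C@]1(C)[C@]2([O-])[C@H]3[C@@H](O[Si](C)(C)C(C)(C)C)CC(=C)[C@@H]2[C@@]3(C)CC[C@H]1O[Si](CC)(CC)CC.[Li+] | intermediate
19 | tricyclic C5 methyl oxalate (same skeleton and substituents as 18, C5–OC(O)CO2Me on the side of the C1–C3 bridge) | CC(C)(C)OC(=O)[C@]1(C)[C@]2(OC(=O)C(=O)OC)[C@H]3[C@@H](O[Si](C)(C)C(C)(C)C)CC(=C)[C@@H]2[C@@]3(C)CC[C@H]1O[Si](CC)(CC)CC | intermediate
20 | C5-deoxy tricyclic tert-butyl ester (1S-OTBS, 3-methylidene, 6-CO2tBu, 7R-OTES) | CC(C)(C)OC(=O)[C@]1(C)[C@@H]2[C@H]3[C@@H](O[Si](C)(C)C(C)(C)C)CC(=C)[C@@H]2[C@@]3(C)CC[C@H]1O[Si](CC)(CC)CC | intermediate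
21 | tricyclic primary alcohol (6-CH2OH, 7R-OTES, 1S-OTBS, 3-methylidene) | OC[C@]1(C)[C@@H]2[C@H]3[C@@H](O[Si](C)(C)C(C)(C)C)CC(=C)[C@@H]2[C@@]3(C)CC[C@H]1O[Si](CC)(CC)CC | intermediate
22 | tricyclic diol (6-CH2OH, 7R-OH, 1S-OTBS, 3-methylidene) | OC[C@]1(C)[C@@H]2[C@H]3[C@@H](O[Si](C)(C)C(C)(C)C)CC(=C)[C@@H]2[C@@]3(C)CC[C@H]1O | intermediate
23 | angelic acid, (2Z)-2-methylbut-2-enoic acid | C/C=C(/C)C(=O)O | starting material
24 | angelic 2,4,6-trichlorobenzoic anhydride | C/C=C(/C)C(=O)OC(=O)c1c(Cl)cc(Cl)cc1Cl | intermediate
25 | bis-angelate TBS ether (6-CH2OAng, 7R-OAng, 1S-OTBS, 3-methylidene) | C/C=C(/C)C(=O)OC[C@]1(C)[C@@H]2[C@H]3[C@@H](O[Si](C)(C)C(C)(C)C)CC(=C)[C@@H]2[C@@]3(C)CC[C@H]1OC(=O)/C(C)=C\C | intermediate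
26 | bis-angelate C1 alcohol (1S-OH, 3-methylidene) | C/C=C(/C)C(=O)OC[C@]1(C)[C@@H]2[C@H]3[C@@H](O)CC(=C)[C@@H]2[C@@]3(C)CC[C@H]1OC(=O)/C(C)=C\C | intermediate
27 | bis-angelate 3-methylidene-1-ketone (deconjugated) | C/C=C(/C)C(=O)OC[C@]1(C)[C@@H]2[C@H]3C(=O)CC(=C)[C@@H]2[C@@]3(C)CC[C@H]1OC(=O)/C(C)=C\C | intermediate
28 | CNP0240716.2, (4R,5S,6S,7R,10R,11R)-longipin-2-en-1-one bearing angelate on the C6 CH2O and on O7 | C/C=C(/C)C(=O)OC[C@]1(C)[C@@H]2[C@H]3C(=O)C=C(C)[C@@H]2[C@@]3(C)CC[C@H]1OC(=O)/C(C)=C\C | target

**Step count and risks**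

Total step count: 18. Longest linear sequence: 17 steps (1–7 and 9–18, from geranyl acetate).

Step 12 (key cycloaddition). The alkene is deactivated by the allylic silyloxy group held anti to the incoming ketene, so cycloaddition may be slower than ketene dimerization, and facial control may erode at reflux. The fallback sets out from 14. Condensation with pyrrolidine (EDC·HCl, HOBt, CH2Cl2) should give pyrrolidine amide F1. Tf2O and 2,4,6-collidine in 1,2-dichloroethane at 80 °C should then generate the more electrophilic vinylketeniminium ion (Ghosez-type keteniminium–alkene [2+2]), expected to close with the same regio- and facial preferences to cyclobutaniminium triflate F2. Hydrolysis with aqueous NaHCO3 comes back to the route at 17.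

Step 13 (aldol ring closure). The ester enolate may lose the β-silyloxy group, the amide base may reduce the strained ketone or promote intermolecular aldol, and the aldolate may revert before it is trapped. The fallback sets out from 17. Deprotonation with LDA in the presence of TMSCl (internal quench, THF, −100 °C) should trap the enolate as silyl ketene acetal F3 before it can eliminate. BF3·OEt2 in CH2Cl2 at −78 °C should then activate the cyclobutanone for an intramolecular Mukaiyama aldol to tertiary alcohol F4. Acylation with methyl chlorooxoacetate, pyridine and DMAP comes back to the route at 19.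

Step 14 (radical deoxygenation). Hydrogen transfer from the bulky stannane to the hindered C5 radical may be slow, which would let ring-opening β-scission of the cyclobutane compete. The fallback sets out from 19. Half-saponification with CsOH (1 equiv, THF/H2O, 0 °C) should give cesium oxalate F5. Visible-light photoredox decarboxylation (Ir[dF(CF3)ppy]2(dtbbpy)PF6 cat., blue LEDs, rt, excess methyl thioglycolate as a small hydrogen-atom donor) should generate the same radical at room temperature and quench it faster, coming back to the route at 20.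

**Further compounds**

F1 | step 12 | pyrrolidine amide of acid 14 | O=C(/C=C(\C)C[C@H](O[Si](C)(C)C(C)(C)C)/C=C(\C)CC[C@@H](O[Si](CC)(CC)CC)C(C)C(=O)OC(C)(C)C)N1CCCC1
F2 | step 12 | cyclobutaniminium triflate (pyrrolidinium ylidene corresponding to 17) | C4CC[N+](C4)=C1[C@H]2[C@@H](O[Si](C)(C)C(C)(C)C)CC(=C)[C@@H]1[C@@]2(C)CC[C@@H](O[Si](CC)(CC)CC)C(C)C(=O)OC(C)(C)C.[O-]S(=O)(=O)C(F)(F)F
F3 | step 13 | tert-butyl trimethylsilyl ketene acetal of 17 | O=C1[C@H]2[C@@H](O[Si](C)(C)C(C)(C)C)CC(=C)[C@@H]1[C@@]2(C)CC[C@@H](O[Si](CC)(CC)CC)C(C)=C(O[Si](C)(C)C)OC(C)(C)C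
F4 | step 13 | tricyclic C5 tertiary alcohol (free aldol adduct) | CC(C)(C)OC(=O)[C@]1(C)[C@]2(O)[C@H]3[C@@H](O[Si](C)(C)C(C)(C)C)CC(=C)[C@@H]2[C@@]3(C)CC[C@H]1O[Si](CC)(CC)CC
F5 | step 14 | cesium oxalate of the C5 alcohol | CC(C)(C)OC(=O)[C@]1(C)[C@]2(OC(=O)C(=O)[O-])[C@H]3[C@@H](O[Si](C)(C)C(C)(C)C)CC(=C)[C@@H]2[C@@]3(C)CC[C@H]1O[Si](CC)(CC)CC.[Cs+]
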